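**Plan**

- Numbering: 6,8-dioxabicyclo[3.2.2]nonan-7-one core. C1 is the bridgehead with the acetoxy chain, C2 the CHOH, C3–C4 the CH2CH2, C5 the methyl bridgehead, O6–C7(=O) the lactone bridge, and O8–C9 the ether bridge (C9 carries the hydroxy chain).
- Retrosynthesis: after protecting-group removal and return of C2 to the ketone, one operation cuts the lactone acyl bond O6–C7, the ether bond O8–C9 and the C3–C4 bond. This gives an α-hydroxy-β-keto ester (C1–C3, O8, C7, acetoxy chain) and a 2,3-epoxy triflate (C4, C5, C9, hydroxy chain).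
- Enabling feature: the oxepane ring C1–C2–C3–C4–C5–C9–O8 splits into O8–C1–C2–C3, an α-ketol that acts as a 1,4-O,C-dinucleophile, and C4–C5–C9. In the latter, the trans O6/O8 pattern on quaternary C5 and on C9 is that of a trisubstituted epoxide opened at C9, and C4 is the carbinol carbon of the parent allylic alcohol, so it is a 1,3-bis-electrophile for a (4+3) annulation.
- Forward: the two fragments are made in parallel. The annulation closes the oxepane (C3–C4, then O8–C9), and the C5 alkoxide set free closes the dioxanone and seven-membered lactone rings onto the C1 ester. Silyl-to-acetate exchange, C2 reduction and PMB removal finish the route.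
- Stereochemistry: C5 and C9 come from Sharpless epoxidation (D-tartrate), with inversion at C9 in the annulation. C1 comes from catalytic asymmetric α-hydroxylation and C2 from CBS reduction. The Z alkene of the hydroxy chain comes from nerol, that of the acetoxy chain from a Z-selective Wittig reaction of an α-silyloxy ketone.

Key step: step 8

Assumption: in step 7 the ligand enantiomer that gives the (2R)-alcohol is chosen by a test run.
Remark: 8 is written as its sodium salt; 12 and 13 are written as neutral compounds but are lithium alkoxides in the flask.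

**Route**

Step 1
Reactants: 1 nerol [(2Z)-3,7-dimethylocta-2,6-dien-1-ol]
Product: 2 neryl 4-methoxybenzyl ether
Conditions: NaH, 4-methoxybenzyl chloride, Bu4NI (cat.), THF/DMF, 0 °C → rt
Reagents that add atoms: 4-methoxybenzyl chloride, COc1ccc(CCl)cc1
Why: Williamson etherification of the primary allylic alkoxide should proceed without touching either alkene and installs the one protecting group that has to last to the final step.

Step 2
Reactants: 2 neryl 4-methoxybenzyl ether
Product: 3 (2E,6Z)-8-[(4-methoxybenzyl)oxy]-2,6-dimethylocta-2,6-dien-1-ol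
Conditions: SeO2 (cat.), t-BuOOH, salicylic acid (cat.), CH2Cl2, rt
Reagents that add atoms: tert-butyl hydroperoxide (oxygen, relayed through SeO2), CC(C)(C)OO
Why: SeO2-catalysed allylic oxidation (ene reaction, then [2,3]-sigmatropic shift) should hydroxylate the E-methyl group of the electron-richer terminal alkene, the other alkene being deactivated by its allylic ether oxygen, and gives the (E)-allylic alcohol that directs the next step.

Step 3
Reactants: 3 (2E,6Z)-8-[(4-methoxybenzyl)oxy]-2,6-dimethylocta-2,6-dien-1-ol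
Product: 4 [(2R,3R)-3-{(3Z)-5-[(4-methoxybenzyl)oxy]-3-methylpent-3-en-1-yl}-2-methyloxiran-2-yl]methanol
Conditions: Ti(OiPr)4 (cat.), D-(−)-diethyl tartrate (cat.), t-BuOOH, 4 Å MS, CH2Cl2, −20 °C
Reagents that add atoms: tert-butyl hydroperoxide, CC(C)(C)OO
Why: Sharpless asymmetric epoxidation of the (E)-2-methyl-2-alkenol with the D-tartrate ligand should deliver oxygen to the face that gives the (2R,3R)-epoxide, and the second alkene, which has no free allylic hydroxyl, should stay intact.

Step 4
Reactants: 4 [(2R,3R)-3-{(3Z)-5-[(4-methoxybenzyl)oxy]-3-methylpent-3-en-1-yl}-2-methyloxiran-2-yl]methanol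
Product: 5 [(2R,3R)-3-{(3Z)-5-[(4-methoxybenzyl)oxy]-3-methylpent-3-en-1-yl}-2-methyloxiran-2-yl]methyl trifluoromethanesulfonate
Conditions: Tf2O, 2,6-lutidine, CH2Cl2, −78 °C; cold aqueous work-up, used at once
Reagents that add atoms: trifluoromethanesulfonic anhydride, O=S(=O)(OS(=O)(=O)C(F)(F)F)C(F)(F)F
Why: O-sulfonylation of the primary epoxy alcohol with a hindered pyridine base at low temperature is the standard route to 2,3-epoxy triflates and touches neither stereocentre.

Step 5
Reactants: 6 (4-carboxybutyl)triphenylphosphonium bromide; 7 1-{[tert-butyl(dimethyl)silyl]oxy}propan-2-one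
Product: 9 methyl (5Z)-7-{[tert-butyl(dimethyl)silyl]oxy}-6-methylhept-5-enoate, via sodium heptenoate 8 (not isolated)
Conditions: NaN(SiMe3)2 (2.1 equiv), THF/DMPU, 0 °C; 7, −78 °C → rt; then MeI, DMF, rt
Reagents that add atoms: iodomethane, CI
Why: Wittig olefination of the α-silyloxy methyl ketone with the non-stabilised carboxylate-bearing ylide should give the Z-trisubstituted alkene (silyloxymethyl cis to the chain), the known bias of α-oxygenated ketones, and the sodium carboxylate is then O-methylated in the same flask by SN2 reaction with iodomethane.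

Step 6
Reactants: 9 methyl (5Z)-7-{[tert-butyl(dimethyl)silyl]oxy}-6-methylhept-5-enoate
Product: 10 methyl (5Z)-2-acetyl-7-{[tert-butyl(dimethyl)silyl]oxy}-6-methylhept-5-enoate (C2 not defined)
Conditions: LiN(iPr)2, THF, −78 °C; N-methoxy-N-methylacetamide, −78 → −20 °C; aq NH4Cl
Reagents that add atoms: N-methoxy-N-methylacetamide, CC(=O)N(C)OC
Why: Crossed Claisen-type C-acylation of the lithium ester enolate by the N-methoxy-N-methylamide should stop at the chelated tetrahedral adduct, so the β-keto ester appears only on quenching, and its new stereocentre is labile and is fixed in the next step.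

Step 7
Reactants: 10 methyl (5Z)-2-acetyl-7-{[tert-butyl(dimethyl)silyl]oxy}-6-methylhept-5-enoate
Product: 11 methyl (2R,5Z)-2-acetyl-7-{[tert-butyl(dimethyl)silyl]oxy}-2-hydroxy-6-methylhept-5-enoate
Conditions: Ni(ClO4)2·6H2O (cat.), 4,6-dibenzofurandiyl-2,2'-bis(4-phenyl-2-oxazoline) (cat., with the enantiomer chosen to give the (2R)-alcohol 11), 3-phenyl-2-(phenylsulfonyl)oxaziridine, 4 Å MS, CH2Cl2, rt
Reagents that add atoms: 3-phenyl-2-(phenylsulfonyl)oxaziridine, O=S(=O)(N1OC1c1ccccc1)c1ccccc1
Why: Catalytic enantioselective α-hydroxylation of a β-keto ester, in which the divalent nickel bis(oxazoline) complex holds the substrate as a two-point chelated enolate and the N-sulfonyloxaziridine transfers oxygen to its open face, should set the quaternary (2R)-carbinol while sparing the trisubstituted alkene.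

Step 8
Reactants: 11 methyl (2R,5Z)-2-acetyl-7-{[tert-butyl(dimethyl)silyl]oxy}-2-hydroxy-6-methylhept-5-enoate; 5 [(2R,3R)-3-{(3Z)-5-[(4-methoxybenzyl)oxy]-3-methylpent-3-en-1-yl}-2-methyloxiran-2-yl]methyl trifluoromethanesulfonate
Product: 14 (1R,5R,9S)-1-[(3Z)-5-{[tert-butyl(dimethyl)silyl]oxy}-4-methylpent-3-en-1-yl]-9-{(3Z)-5-[(4-methoxybenzyl)oxy]-3-methylpent-3-en-1-yl}-5-methyl-6,8-dioxabicyclo[3.2.2]nonane-2,7-dione, via epoxy ketone 12 (not isolated), via oxepane hydroxy ester 13 (not isolated)
Conditions: LiN(SiMe3)2 (2.1 equiv), THF, −78 °C; 5, −78 → −40 °C; then DMPU, −40 °C → rt; aq NH4Cl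
Reagents that add atoms: none
Why: Proposed new method: the dilithium dianion of 11 (tertiary alkoxide plus methyl-ketone enolate, the only enolisable site) is C-alkylated by the primary triflate of 5 at −78 °C to give 12 (C3–C4 bond), the tertiary alkoxide then opens the trisubstituted epoxide at its secondary carbon with inversion to give oxepane 13 (O8–C9 bond), and the C5 alkoxide set free attacks the methyl ester across the ring to close the lactone bridge. The closest known reaction type is the domino C-/O-alkylation of 1,3-dicarbonyl dianions with epihalohydrin-type 1,3-bis-electrophiles, a (3+2) annulation to tetrahydrofurans, extended here to an α-ketol dianion as 1,4-C,O-dinucleophile in a (4+3) sense. The oxepane closes by 7-endo-tet epoxide opening, and the 1,4-dioxan-2-one ring, which also completes the seven-membered lactone ring, closes by 6-exo-trig acyl substitution. C9 is set by SN2 inversion of the (3R)-epoxide carbon, C5 is carried unchanged from the Sharpless epoxide and C1 from 11, and only this combination places ester and alkoxide on the same face for bridging. The step needs C- over O-alkylation, secured by the lithium enolate–triflate pairing at low temperature and by the hindered, acceptor-stabilised alkoxide, and it needs attack at the secondary instead of the quaternary epoxide carbon, secured by strictly basic SN2 conditions under which the competing 6-exo closure would have to form a di-tertiary ether at a fully substituted carbon. Once bridged, C1 is a bridgehead, so the methoxide released should not trigger retro-Claisen cleavage of the β-keto lactone.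

Step 9
Reactants: 14 silyl-protected bridged keto lactone
Product: 15 (1R,5R,9S)-1-[(3Z)-5-hydroxy-4-methylpent-3-en-1-yl]-9-{(3Z)-5-[(4-methoxybenzyl)oxy]-3-methylpent-3-en-1-yl}-5-methyl-6,8-dioxabicyclo[3.2.2]nonane-2,7-dione
Conditions: HF·pyridine, pyridine, THF, 0 °C → rt
Reagents that add atoms: none
Why: Fluoride cleavage of the primary allylic silyl ether under buffered conditions should free the alcohol without opening the bridged lactone or the benzyl-type ether.

Step 10
Reactants: 15 primary allylic alcohol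
Product: 16 (2Z)-5-[(1R,5R,9S)-9-{(3Z)-5-[(4-methoxybenzyl)oxy]-3-methylpent-3-en-1-yl}-5-methyl-2,7-dioxo-6,8-dioxabicyclo[3.2.2]nonan-1-yl]-2-methylpent-2-en-1-yl acetate
Conditions: Ac2O, pyridine, DMAP (cat.), CH2Cl2, 0 °C
Reagents that add atoms: acetic anhydride, CC(=O)OC(C)=O
Why: DMAP-catalysed acylation should be clean because the primary allylic hydroxyl is the only nucleophilic site in the molecule at this stage.

Step 11
Reactants: 16 keto acetate
Product: 17 (2Z)-5-[(1R,2S,5R,9S)-2-hydroxy-9-{(3Z)-5-[(4-methoxybenzyl)oxy]-3-methylpent-3-en-1-yl}-5-methyl-7-oxo-6,8-dioxabicyclo[3.2.2]nonan-1-yl]-2-methylpent-2-en-1-yl acetate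
Conditions: (R)-2-methyl-CBS-oxazaborolidine (cat.), catecholborane, toluene, −78 → −40 °C
Reagents that add atoms: none
Why: Corey–Bakshi–Shibata reduction, in which the (R)-oxazaborolidine tells the quaternary bridgehead C1 from the C3 methylene, should deliver hydride to the ketone face flanked by the ether bridge O8–C9 and so give the (2S)-alcohol with its hydroxyl on the side of the lactone bridge, a sense that should agree with the steric bias of the bicycle, while lactone, acetate and alkenes are left alone.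

Step 12
Reactants: 17 PMB-protected hydroxy acetate
Product: 18 (2Z)-5-[(1R,2S,5R,9S)-2-hydroxy-9-[(3Z)-5-hydroxy-3-methylpent-3-en-1-yl]-5-methyl-7-oxo-6,8-dioxabicyclo[3.2.2]nonan-1-yl]-2-methylpent-2-en-1-yl acetate (CNP0174851.1)
Conditions: DDQ, CH2Cl2/pH 7 buffer, 0 °C
Reagents that add atoms: none
Why: Oxidative cleavage of the 4-methoxybenzyl ether by DDQ (hydride abstraction, then hydrolysis of the hemiacetal) should release the primary allylic alcohol without affecting acetate, lactone or the secondary alcohol.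

**Compound list**

1 | nerol, (2Z)-3,7-dimethylocta-2,6-dien-1-ol | CC(C)=CCC/C(C)=C\CO | starting material
2 | neryl 4-methoxybenzyl ether | CC(C)=CCC/C(C)=C\COCc1ccc(OC)cc1 | intermediate
3 | (2E,6Z)-8-[(4-methoxybenzyl)oxy]-2,6-dimethylocta-2,6-dien-1-ol | OC/C(C)=C/CC/C(C)=C\COCc1ccc(OC)cc1 | intermediate
4 | [(2R,3R)-3-{(3Z)-5-[(4-methoxybenzyl)oxy]-3-methylpent-3-en-1-yl}-2-methyloxiran-2-yl]methanol | OC[C@@]1(C)O[C@@H]1CC/C(C)=C\COCc1ccc(OC)cc1 | intermediate
5 | [(2R,3R)-3-{(3Z)-5-[(4-methoxybenzyl)oxy]-3-methylpent-3-en-1-yl}-2-methyloxiran-2-yl]methyl trifluoromethanesulfonate | FC(F)(F)S(=O)(=O)OC[C@@]1(C)O[C@@H]1CC/C(C)=C\COCc1ccc(OC)cc1 | intermediate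
6 | (4-carboxybutyl)triphenylphosphonium bromide | OC(=O)CCCC[P+](c1ccccc1)(c1ccccc1)c1ccccc1.[Br-] | starting material
7 | 1-{[tert-butyl(dimethyl)silyl]oxy}propan-2-one | CC(=O)CO[Si](C)(C)C(C)(C)C | starting material
8 | sodium (5Z)-7-{[tert-butyl(dimethyl)silyl]oxy}-6-methylhept-5-enoate | CC(C)(C)[Si](C)(C)OC/C(C)=C\CCCC(=O)[O-].[Na+] | intermediate
9 | methyl (5Z)-7-{[tert-butyl(dimethyl)silyl]oxy}-6-methylhept-5-enoate | CC(C)(C)[Si](C)(C)OC/C(C)=C\CCCC(=O)OC | intermediate
10 | methyl (5Z)-2-acetyl-7-{[tert-butyl(dimethyl)silyl]oxy}-6-methylhept-5-enoate | CC(C)(C)[Si](C)(C)OC/C(C)=C\CCC(C(C)=O)C(=O)OC | intermediate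
11 | methyl (2R,5Z)-2-acetyl-7-{[tert-butyl(dimethyl)silyl]oxy}-2-hydroxy-6-methylhept-5-enoate | CC(C)(C)[Si](C)(C)OC/C(C)=C\CC[C@@](O)(C(C)=O)C(=O)OC | intermediate
12 | methyl (2R)-2-[(3Z)-5-{[tert-butyl(dimethyl)silyl]oxy}-4-methylpent-3-en-1-yl]-2-hydroxy-5-[(2R,3R)-3-{(3Z)-5-[(4-methoxybenzyl)oxy]-3-methylpent-3-en-1-yl}-2-methyloxiran-2-yl]-3-oxopentanoate (epoxy ketone) | CC(C)(C)[Si](C)(C)OC/C(C)=C\CC[C@](O)(C(=O)OC)C(=O)CC[C@@]1(C)O[C@@H]1CC/C(C)=C\COCc1ccc(OC)cc1 | intermediate
13 | methyl (2R,6R,7S)-2-[(3Z)-5-{[tert-butyl(dimethyl)silyl]oxy}-4-methylpent-3-en-1-yl]-6-hydroxy-7-{(3Z)-5-[(4-methoxybenzyl)oxy]-3-methylpent-3-en-1-yl}-6-methyl-3-oxooxepane-2-carboxylate (oxepane hydroxy ester) | CC(C)(C)[Si](C)(C)OC/C(C)=C\CC[C@@]1(C(=O)OC)O[C@@H](CC/C(C)=C\COCc2ccc(OC)cc2)[C@](C)(O)CCC1=O | intermediate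
14 | (1R,5R,9S)-1-[(3Z)-5-{[tert-butyl(dimethyl)silyl]oxy}-4-methylpent-3-en-1-yl]-9-{(3Z)-5-[(4-methoxybenzyl)oxy]-3-methylpent-3-en-1-yl}-5-methyl-6,8-dioxabicyclo[3.2.2]nonane-2,7-dione | CC(C)(C)[Si](C)(C)OC/C(C)=C\CC[C@@]12O[C@@H](CC/C(C)=C\COCc3ccc(OC)cc3)[C@@](C)(CCC1=O)OC2=O | intermediate
15 | (1R,5R,9S)-1-[(3Z)-5-hydroxy-4-methylpent-3-en-1-yl]-9-{(3Z)-5-[(4-methoxybenzyl)oxy]-3-methylpent-3-en-1-yl}-5-methyl-6,8-dioxabicyclo[3.2.2]nonane-2,7-dione | OC/C(C)=C\CC[C@@]12O[C@@H](CC/C(C)=C\COCc3ccc(OC)cc3)[C@@](C)(CCC1=O)OC2=O | intermediate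
16 | (2Z)-5-[(1R,5R,9S)-9-{(3Z)-5-[(4-methoxybenzyl)oxy]-3-methylpent-3-en-1-yl}-5-methyl-2,7-dioxo-6,8-dioxabicyclo[3.2.2]nonan-1-yl]-2-methylpent-2-en-1-yl acetate | CC(=O)OC/C(C)=C\CC[C@@]12O[C@@H](CC/C(C)=C\COCc3ccc(OC)cc3)[C@@](C)(CCC1=O)OC2=O | intermediate
17 | (2Z)-5-[(1R,2S,5R,9S)-2-hydroxy-9-{(3Z)-5-[(4-methoxybenzyl)oxy]-3-methylpent-3-en-1-yl}-5-methyl-7-oxo-6,8-dioxabicyclo[3.2.2]nonan-1-yl]-2-methylpent-2-en-1-yl acetate | CC(=O)OC/C(C)=C\CC[C@@]12O[C@@H](CC/C(C)=C\COCc3ccc(OC)cc3)[C@@](C)(CC[C@@H]1O)OC2=O | intermediate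
18 | (2Z)-5-[(1R,2S,5R,9S)-2-hydroxy-9-[(3Z)-5-hydroxy-3-methylpent-3-en-1-yl]-5-methyl-7-oxo-6,8-dioxabicyclo[3.2.2]nonan-1-yl]-2-methylpent-2-en-1-yl acetate | CC(=O)OC/C(C)=C\CC[C@@]12O[C@@H](CC/C(C)=C\CO)[C@@](C)(CC[C@@H]1O)OC2=O | target

**Step count and risks**

Total step count: 12. Longest linear sequence: 9 steps (steps 1–4, then 8–12).

Steps most likely to fail:

1. Step 8 (Proposed new method). The tertiary alkoxide may close onto the quaternary epoxide carbon to give a six-membered ether instead of the oxepane, or may react so slowly that α-ketol rearrangement competes on warming. The fallback uses known chemistry and turns the wrong regiochemistry to use. It sets out from 11 and 5: the dianion alkylation is quenched at −78 °C with acetic acid and epoxy ketone 12 is isolated. Camphorsulfonic acid in CH2Cl2 at 0 °C should then promote the usual exo, Markovnikov epoxy-alcohol cyclisation at the tertiary carbon and give the oxane regioisomer F1, which carries an exocyclic secondary carbinol. Mesylation (MsCl, Et3N) gives the mesylate F2. Warming F2 with Zn(OAc)2 in aqueous acetic acid should cause the 1,2-oxygen-shift ring expansion of a 2-(1-sulfonyloxyalkyl)oxane: the ring oxygen displaces the mesylate with inversion, and water opens the bicyclic oxonium ion at the tertiary ring carbon. This double inversion at C5 and single inversion at C9 reproduce the configuration of 13, and the silyl ether is lost under these conditions, giving the desilylated oxepane hydroxy ester F3. DBU in toluene then closes the lactone, and the sequence comes back to the route at 15.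

2. Step 7. Enantioselection may be poor for an acyclic methyl ester, or the catalyst may fail to enolise the α-branched substrate. The fallback replaces asymmetric catalysis by resolution through diastereomers. It sets out from 10, which is hydroxylated without a chiral catalyst (same oxaziridine, K2CO3, CH2Cl2) to the racemic hydroxy keto ester F4. F4 (two equivalents relative to 5) is taken through the conditions of step 8. The (2R)-half should give 14, while the (2S)-half can only reach the C2-epimeric oxepane hydroxy ester F5, whose ester and tertiary hydroxyl lie on opposite faces and cannot bridge; F5 is removed by chromatography. The fallback comes back to the route at 14.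

3. Step 11. Facial selectivity of hydride delivery to the bicyclic ketone may be poor or reversed, or the hindered ketone may be slow with the oxazaborolidine. The fallback corrects the configuration by substitution instead of by face control. It sets out from 16, which is reduced with NaBH4 and CeCl3·7H2O in MeOH at −78 °C. The C2-epimeric (2R)-alcohol F6 is inverted by a Mitsunobu reaction (chloroacetic acid, PPh3, diisopropyl azodicarboxylate, toluene) to the (2S)-chloroacetate F7. Thiourea and NaHCO3 in ethanol then remove the chloroacetyl group selectively in the presence of the acetate, and the fallback comes back to the route at 17.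

Further compounds
F1 | step 8 | methyl (2R,6S)-2-[(3Z)-5-{[tert-butyl(dimethyl)silyl]oxy}-4-methylpent-3-en-1-yl]-6-{(1R,4Z)-1-hydroxy-6-[(4-methoxybenzyl)oxy]-4-methylhex-4-en-1-yl}-6-methyl-3-oxooxane-2-carboxylate | CC(C)(C)[Si](C)(C)OC/C(C)=C\CC[C@@]1(C(=O)OC)O[C@](C)([C@H](O)CC/C(C)=C\COCc2ccc(OC)cc2)CCC1=O
F2 | step 8 | methyl (2R,6S)-2-[(3Z)-5-{[tert-butyl(dimethyl)silyl]oxy}-4-methylpent-3-en-1-yl]-6-{(1R,4Z)-6-[(4-methoxybenzyl)oxy]-4-methyl-1-[(methylsulfonyl)oxy]hex-4-en-1-yl}-6-methyl-3-oxooxane-2-carboxylate | CC(C)(C)[Si](C)(C)OC/C(C)=C\CC[C@@]1(C(=O)OC)O[C@](C)([C@H](OS(C)(=O)=O)CC/C(C)=C\COCc2ccc(OC)cc2)CCC1=O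
F3 | step 8 | methyl (2R,6R,7S)-6-hydroxy-2-[(3Z)-5-hydroxy-4-methylpent-3-en-1-yl]-7-{(3Z)-5-[(4-methoxybenzyl)oxy]-3-methylpent-3-en-1-yl}-6-methyl-3-oxooxepane-2-carboxylate | OC/C(C)=C\CC[C@@]1(C(=O)OC)O[C@@H](CC/C(C)=C\COCc2ccc(OC)cc2)[C@](C)(O)CCC1=O
F4 | step 7 | methyl (5Z)-2-acetyl-7-{[tert-butyl(dimethyl)silyl]oxy}-2-hydroxy-6-methylhept-5-enoate (racemic) | CC(C)(C)[Si](C)(C)OC/C(C)=C\CCC(O)(C(C)=O)C(=O)OC
F5 | step 7 | methyl (2S,6R,7S)-2-[(3Z)-5-{[tert-butyl(dimethyl)silyl]oxy}-4-methylpent-3-en-1-yl]-6-hydroxy-7-{(3Z)-5-[(4-methoxybenzyl)oxy]-3-methylpent-3-en-1-yl}-6-methyl-3-oxooxepane-2-carboxylate | CC(C)(C)[Si](C)(C)OC/C(C)=C\CC[C@]1(C(=O)OC)O[C@@H](CC/C(C)=C\COCc2ccc(OC)cc2)[C@](C)(O)CCC1=O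
F6 | step 11 | (2Z)-5-[(1R,2R,5R,9S)-2-hydroxy-9-{(3Z)-5-[(4-methoxybenzyl)oxy]-3-methylpent-3-en-1-yl}-5-methyl-7-oxo-6,8-dioxabicyclo[3.2.2]nonan-1-yl]-2-methylpent-2-en-1-yl acetate | CC(=O)OC/C(C)=C\CC[C@@]12O[C@@H](CC/C(C)=C\COCc3ccc(OC)cc3)[C@@](C)(CC[C@H]1O)OC2=O
F7 | step 11 | (1R,2S,5R,9S)-1-[(3Z)-5-acetoxy-4-methylpent-3-en-1-yl]-9-{(3Z)-5-[(4-methoxybenzyl)oxy]-3-methylpent-3-en-1-yl}-5-methyl-7-oxo-6,8-dioxabicyclo[3.2.2]nonan-2-yl chloroacetate | CC(=O)OC/C(C)=C\CC[C@@]12O[C@@H](CC/C(C)=C\COCc3ccc(OC)cc3)[C@@](C)(CC[C@@H]1OC(=O)CCl)OC2=O
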